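common to all: partner 28.6 mM

|  | solid substrate | remark | time |
|---|---|---|---|
| teal | 26 mM | the very flask that is asked about, followed so far |  |
| grey | 13 mM | run made earlier |  |
| flask | 26 mM |  | 30 min |

| run | time / min | product / % | solid substrate / % |
|---|---|---|---|
| teal | 1.33 | 2 | 94 |
| teal | 2.00 | 3 | 87 |
| teal | 3.00 | 3 | 87 |
| teal | 5.00 | 7 | 79 |
| teal | 10.0 | 24 | 58 |
| teal | 15.0 | 43 | 37 |
| grey | 0.833 | 1 | 92 |
| grey | 2.50 | 7 | 77 |
| grey | 4.00 | 14 | 64 |
| grey | 6.00 | 23 | 45 |
| grey | 10.0 | 51 | 15 |
| grey | 12.0 | 63 | 2 |

(readings scatter by 1.5 percentage points)

- solid, in amounts per volume of the solution: solid substrate
- the earlier runs were read with a standard deviation of 1.5 percentage points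
- at the start none of the solid substrate is in solution

- summer: doubling the solubility of the solid substrate, all else as stated
- midnight: doubling the dissolution coefficient of the solid substrate, all else as stated
- spring: doubling the amount of partner, all else as stated

* amount of product at 30 min, in percent of the solid substrate charged
* the change that raises the amount of product at 30 min, in percent of the solid substrate charged most ("none" if none brings more than 2 percentage points) (summer / midnight / spring / none)
* amount of product at 30 min, in percent of the solid substrate charged, after spring

A subtraction comes first. Between 1.33 min and 15.0 min the teal solid substrate falls from 94 % to 37 % of its charge, and the grey solid, with half the load, falls from 92 % to 2 % between 0.833 min and 12.0 min: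

teal fall = 1.08 mM min⁻¹

grey fall = 1.05 mM min⁻¹

These readings are close, so in both runs the solid leaves at a steady, nearly zero-order pace. That pace gives a count of turnovers of the charge:

charge count = fall per minute × time ÷ charge = 1.25

For the teal flask, a count above one puts the estimated empty point at 24.0 min, before the asked time.

Take the settings in turn. By hand, doubling the solubility (summer) or the dissolution coefficient (midnight) doubles the fall, so the count becomes 2.50 and the teal solid empties at 12.0 min: the same charge, delivered earlier. Doubling the partner (spring) is reckoned here to leave the count as it is, but acts on the 20.0 % of the teal charge that at 15.0 min reads as neither solid nor product. The count gives no yield; as an estimate, with the solid due out before the asked time, it favours spring.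

The forecast puts the product at 81 % and names spring as best, with 97 % after it, on the ground that “Doubling partner doubles the reaction rate”.

The flask gives 76.5 %, and spring gives 98.7 %, a gain of 22 percentage points against 9.5 points for summer and 8.5 points for midnight.

    2 starting material ⇌ resting dimer, settled at all times (K = 75.0 L mol⁻¹)
    starting material + partner → product (k = 12.0 L mol⁻¹ min⁻¹)
    solid substrate ⇌ starting material, rate k3*(cs3 - [starting material]) while solid is left; crystals form when [starting material] > cs3 (solubility = 13.0 mM, k = 0.100 min⁻¹)

At 30.0 min, with the count at 1.25, the teal flask holds 0 % solid substrate beside 14.9 % starting material and 8.65 % resting dimer, a resting state the count does not contain. The same flask read at 12 min has a count of 0.500, which reckons 50.0 % of the solid as left, and that flask holds 50.6 %.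

The data are simulated on assumed constants, and the scatter is random.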